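## The problem

Ruixianglangdusu B is a 3,3''-biflavanone. Two 2-(4-methoxyphenyl)chroman-4-one units are joined through C3–C3'', so C4(=O)–C3–C3''–C4''(=O) is a 1,4-diketone held between two pyranone rings (O1, C2, C3, C4, C4a, C8a and the double-primed twin), each fused to a phloroglucinol-type ring A. The configuration is (2S,3R,2''S,3''R): in each half the C2 aryl group is trans to the C3–C3'' bond, and skeleton and stereocentres are related by a twofold axis that only the single methyl ether at O7'' breaks. C3 and C3'' are α to ketones and can be corrected by enolisation, whereas C2 and C2'' change only if the ring opens. C2 and C2'' must therefore be set absolutely and can then steer C3 and C3'' into the trans (diequatorial) arrangement. The C3–C3'' bond joins two tertiary carbons that each neighbour a stereocentre, so it is better carried in from the start than made late. The sensitive points are: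
- the O1–C2 bonds, which base opens by retro-oxa-Michael reaction through the C3 enolate, scrambling C2;
- the 1,4-diketone, which acid can cyclodehydrate;
- the electron-rich rings A;
- in any open-chain precursor, a C2 ether that is benzylic twice over and ionises in acid.

The enabling feature is that C4–C3–C3''–C4'' with its two oxygens is a furan in masked form. A 3,4-disubstituted furan already holds the C3–C3'' bond, its α carbons are C4 and C4'', and each α C–H can be reached by a bromine-bearing C4a of an aryl ether on C2 through exactly the six-membered pyran ring.

## Retrosynthesis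

**17 from 16.** The O7''–CH3 bond is cut last, so everything before it is twofold-symmetric and can be built in two directions at once. In tetraol 16 the two 7-hydroxyls are interchanged by the twofold axis, so one methylation gives 17 whichever reacts, and the chelated 5-hydroxyls stay out. The price is a statistical extent of reaction. The forward step must be neutral, because base opens flavanones.

**16 from 15.** Four O–CH2OMe bonds are cut. Acetal protection is preferred to benzyl for two reasons. In 10 a benzyl ether on O5 would sit ortho to the C4a–Br bond, and the arylpalladium intermediate would close onto the benzyl ring (the textbook benzo[c]chromene closure) in competition with the furan. Hydrogenolysis would also threaten the benzylic C2–O1 bonds. The forward step needs only dilute acid, which the flavanone rings tolerate.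

**15 from 13.** The C3–H and C3''–H bonds are removed, leaving ene-dione 13. The forward reaction is a two-electron reduction followed by equilibration of C3 and C3'' (mixture 14) under control of C2 and C2''. A dissolving-metal reduction in acid is avoided: the dienol of a tetrasubstituted diaryl ene-dione can close back to the furan under acid, which would undo the previous step. A neutral electron-transfer reduction is asked for instead.

**13 from 11.** The two carbonyl oxygens are traced back to furan 11 through endoperoxide 12. Strictly, the furan is the cyclodehydrated form of diketone 15 (same oxidation level), and 13 is the oxidised form. Direct hydrolysis of a 2,5-diarylfuran needs strong aqueous acid and lies on the furan side, so the detour of photooxygenation followed by reduction is taken. It runs cold and neutral.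

**11 from 10.** The C4–C4a and C4''–C4a'' bonds are cut. This removes both pyran rings at once and leaves an open-chain bis(aryl ether) of a simple furan. The neighbouring cuts are weaker: O1–C2 would need a stereocontrolled oxa-Michael closure on a hindered α-substituted enone, and C3–C3'' a coupling of two tertiary centres. The forward reaction must pick the furan α C–H over other C–H bonds in reach and must stay basic to spare the C2 ethers.

**10 from 9 and 3.** The two O1–C8a bonds are cut to diol 9 and bromo-iodoarene 3. A copper-catalysed O-arylation leaves the C2–O bonds untouched, so the carbinol configuration is retained. Displacement at C2 by a phenol would pass through a stabilised cation. The forward step must discriminate C–I from C–Br and couple a hindered secondary alkoxide twice.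

**9 from 8.** Two C2–H bonds are cut. The catalytic enantioselective reduction of diketone 8 sets C2 and C2'' by catalyst control. A twofold reduction also purifies itself: the minor sense ends up mainly in the separable meso diol.

**8 from 6 and 7, 6 from 4.** The aryl–carbonyl bonds are cut to bis(N-methoxy-N-methylamide) 6 and Grignard reagent 7. Amide 6 comes from diacid 4 through dichloride 5. A Friedel–Crafts use of 5 was set aside: a vicinal diacid chloride invites lactone-type by-products and leaves the site of attack to the arene.

**3 from 2 from 1.** The C–Br bond and then the two acetals are removed, back to 5-iodoresorcinol 1. The symmetry of 2 makes the two positions para to an oxygen and ortho to iodine equivalent, so one bromination gives 3.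

## Roads not taken

**Alternative 1:** The rings A are removed first and the succinate core is built stereoselectively. The bis-β-keto ester A1 (dimethyl 2,3-bis(4-methoxybenzoyl)succinate) would be hydrogenated with RuCl2(BINAP) (divalent ruthenium) under dynamic kinetic resolution, and the diol would lactonise to the cis-fused dilactone A2.
- Merit: C2, C3, C2'' and C3'' are fixed in one catalytic operation, and C3/C3'' by ring fusion. This is better than the chosen plan, which relies on equilibration for C3/C3''.
- Weak points: in A2 each lactone ties the C2 oxygen to the carbonyl of the other half. Both lactones must be opened by acylating a ring A, which exposes β-hydroxy ketones (retro-aldol, dehydration). Each O1–C8a bond must then still be made at a 4-methoxybenzylic carbinol.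
- Comparison: the chosen plan has both rings A and all ring bonds in place once the key step is done, and no aldol-type intermediate.

**Alternative 2:** The O1–C8a and C4–C4a bonds of both halves are cut at once. The Stobbe-type diacid A3 ((2E,3E)-2,3-bis(4-methoxybenzylidene)succinic acid) would react twice with aryne A4 (3,5-bis(benzyloxy)benzyne, released by CsF). Each carboxylate oxygen adds, the aryl anion takes the acyl group, and the bis(2'-hydroxychalcone) A5 results.
- Merit: it is clearly shorter, and the whole carbon skeleton appears in one step from simple pieces.
- Weak points: no ring is closed and no stereocentre is set. The double oxa-Michael closure of A5 must create four stereocentres on hindered α-substituted enones with no element of absolute control, so racemic and meso-type mixtures are to be expected.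
- Comparison: the chosen plan is longer, but it fixes the absolute configuration early by a catalytic reduction and closes the rings by C–C bond formation, which cannot touch C2.

**Alternative 3:** The C3–C3'' bond and both O1–C2 bonds are cut. Two molecules of the 4-hydroxychalcone A6 would be oxidised by Ag2O (monovalent silver). The radicals would couple at the α carbons, and each quinone methide would be trapped by its 2'-hydroxyl under a chiral BINOL-derived phosphoric acid to give biflavanone A7.
- Merit: it is the shortest and follows the likely biogenesis; one step makes the central bond and both rings.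
- Weak points: the radical can also couple through ring B carbon or oxygen, the C3–C3'' bond forms as dl and meso pairs, and twofold enantioselective trapping of a bis(quinone methide) is asking much of the acid. The 4'- and 4'''-hydroxyls then need methylation, and the same single 7-O-methylation remains.
- Comparison: the chosen plan has more steps; in return every bond is formed at a predictable place.

Key step: step 7

Assumption 1: in the oxazaborolidine reduction of 8 the conjugated, nearly coplanar 4-methoxyphenyl group is taken to act as the aryl group of an aryl alkyl ketone, and the twisted 4-substituted furan-3-yl group as the alkyl group. On that model the (R)-catalyst gives the (R)-carbinols. The configuration of 9 is to be checked before it is carried on, and the (S)-catalyst is used if the sense is the reverse.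

Assumption 2: with C2 and C2'' fixed, the 2,3-trans/2'',3''-trans isomer 15 is the most stable of the three C3/C3'' epimers, as is usual for 3-substituted flavanones.

## Route

Step 1
Reactants: 1 5-iodobenzene-1,3-diol
Product: 2 1-iodo-3,5-bis(methoxymethoxy)benzene
Conditions: MeOCH2Cl, i-Pr2NEt, CH2Cl2, 0 °C to rt
Reagents that add atoms: chloromethyl methyl ether, COCCl
Why: Twofold O-alkylation of the phenols (Williamson-type) is routine; the acetal is chosen because, unlike a benzyl ether next to the later C–Br bond, it offers no aryl C–H to the arylpalladium intermediate of step 7 and is removed without hydrogenolysis.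

Step 2
Reactants: 2 1-iodo-3,5-bis(methoxymethoxy)benzene
Product: 3 2-bromo-1-iodo-3,5-bis(methoxymethoxy)benzene
Conditions: NBS (1.0 equiv), MeCN, 0 °C to rt, dark
Reagents that add atoms: N-bromosuccinimide, O=C1CCC(=O)N1Br
Why: Electrophilic aromatic bromination; the two equivalent positions para to one oxygen and ortho to the other (next to iodine) react before the position flanked by both acetal oxygens, as with other 5-substituted resorcinol diethers, and one equivalent limits dibromination.

Step 3
Reactants: 4 furan-3,4-dicarboxylic acid
Product: 6 N3,N4-dimethoxy-N3,N4-dimethylfuran-3,4-dicarboxamide, via furan-3,4-dicarbonyl dichloride 5 (not isolated)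
Conditions: (COCl)2, HCONMe2 (cat.), CH2Cl2, 0 °C to rt; evaporate; MeNH(OMe)·HCl, Et3N, CH2Cl2, 0 °C to rt
Reagents that add atoms: N,O-dimethylhydroxylamine hydrochloride, CNOC.Cl
Why: Acid chloride formation and amidation give the bis-amide of the Weinreb ketone synthesis, which fixes where the aryl groups will be attached.

Step 4
Reactants: 6 N3,N4-dimethoxy-N3,N4-dimethylfuran-3,4-dicarboxamide; 7 4-methoxyphenylmagnesium bromide
Product: 8 furan-3,4-diylbis[(4-methoxyphenyl)methanone]
Conditions: 7 (2.6 equiv), THF, 0 °C to rt; 1 M HCl
Reagents that add atoms: none
Why: Weinreb ketone synthesis: each amide takes up one aryl Grignard reagent to give a chelated tetrahedral magnesium adduct that collapses to the ketone only on acidic work-up, so no tertiary alcohol forms.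

Step 5
Reactants: 8 furan-3,4-diylbis[(4-methoxyphenyl)methanone]
Product: 9 (R,R)-furan-3,4-diylbis[(4-methoxyphenyl)methanol]
Conditions: (R)-1-methyl-3,3-diphenyltetrahydro-1H,3H-pyrrolo[1,2-c][1,3,2]oxazaborole (0.4 equiv), BH3·SMe2, THF, −20 °C; MeOH
Reagents that add atoms: none
Why: Corey–Bakshi–Shibata reduction of a diaryl ketone: hydride is delivered inside the ketone–oxazaborolidine–borane complex to one face of each carbonyl, the catalyst telling the conjugated 4-methoxyphenyl group from the twisted furyl group (sense as in assumption 1); each centre is set by the catalyst, and since two are set in turn the minor sense ends up mainly in the meso diol, which is separated.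

Step 6
Reactants: 9 (R,R)-furan-3,4-diylbis[(4-methoxyphenyl)methanol]; 3 2-bromo-1-iodo-3,5-bis(methoxymethoxy)benzene
Product: 10 (R,R)-3,4-bis{[2-bromo-3,5-bis(methoxymethoxy)phenoxy](4-methoxyphenyl)methyl}furan
Conditions: 3 (3 equiv), CuI (0.2 equiv), 3,4,7,8-tetramethyl-1,10-phenanthroline (0.4 equiv), Cs2CO3, toluene, 90 °C
Reagents that add atoms: none
Why: Ullmann-type copper-catalysed O-arylation of a secondary alcohol by an aryl iodide; the copper alkoxide (monovalent copper) attacks C–I far faster than C–Br, and because the C2–O bonds are never broken both carbinol centres are retained.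

Step 7
Reactants: 10 (R,R)-3,4-bis{[2-bromo-3,5-bis(methoxymethoxy)phenoxy](4-methoxyphenyl)methyl}furan
Product: 11 (2R,2''R)-2,2''-bis(4-methoxyphenyl)-5,7,5'',7''-tetrakis(methoxymethoxy)-2H,2''H-furo[3,2-c:4,5-c']dichromene (biflavonoid numbering; the furan oxygen bridges C4 and C4'', the furan β carbons are C3 and C3'')
Conditions: Pd(OAc)2 (0.1 equiv), PCy3·HBF4 (0.2 equiv), K2CO3, t-BuCO2H (0.6 equiv), DMA, 110 °C
Reagents that add atoms: none
Why: Zerovalent palladium, formed from Pd(OAc)2 and the phosphine, adds oxidatively to each C4a–Br bond to give an arylpalladium bromide (divalent palladium); pivalate replaces bromide and removes the neighbouring furan α hydrogen in a concerted metalation–deprotonation, and reductive elimination forms C4–C4a, after which the same sequence on the other half forms C4''–C4a''. The closest known reaction type is the palladium/pivalate intramolecular direct arylation of five-membered heteroarenes by tethered aryl bromides, as used to make furo[3,2-c]chromenes. Each pyran ring (O1, C2, C3, C4, C4a, C8a and its twin) closes as a six-membered ring through a seven-membered palladacycle. No stereocentre is formed, and C2 and C2'' pass through unchanged because the medium is basic and neither their C–H nor their C–O bonds take part. The step needs site selectivity, because each arylpalladium can also reach an ortho C–H of the 4-methoxyphenyl group on the same carbon through a ring of the same size. The furan α C–H is the more acidic and more π-nucleophilic bond and has the lower metalation barrier, the far furan α position would need an eight-membered ring, and the acetal groups put no aryl C–H next to the bromide. Bromide is the only halide left, so there is no chemoselectivity issue.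

Step 8
Reactants: 11 (2R,2''R)-2,2''-bis(4-methoxyphenyl)-5,7,5'',7''-tetrakis(methoxymethoxy)-2H,2''H-furo[3,2-c:4,5-c']dichromene
Product: 13 (Z)-(2R,2''R)-2,2''-bis(4-methoxyphenyl)-5,7,5'',7''-tetrakis(methoxymethoxy)-3,3''-bi(chroman-3-ylidene)-4,4''-dione, via furan endoperoxide 12 (not isolated)
Conditions: O2, visible light, 5,10,15,20-tetraphenylporphyrin (cat.), CH2Cl2, −78 °C; Me2S, −78 °C to rt
Reagents that add atoms: oxygen, O=O
Why: [4+2] cycloaddition of singlet oxygen across the furan α carbons C4 and C4'' (the two faces are interchanged by the twofold axis, so one endoperoxide forms) and reduction by the sulfide give the cis ene-1,4-dione, the known behaviour of 2,5-diarylfurans; the product is taken on without chromatography because its C2–H is vinylogously acidic.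

Step 9
Reactants: 13 (Z)-(2R,2''R)-2,2''-bis(4-methoxyphenyl)-5,7,5'',7''-tetrakis(methoxymethoxy)-3,3''-bi(chroman-3-ylidene)-4,4''-dione
Product: 15 (2S,3R,2''S,3''R)-4',4'''-dimethoxy-5,7,5'',7''-tetrakis(methoxymethoxy)-3,3''-biflavanone, via C3-epimeric diketone mixture 14 (not isolated)
Conditions: SmI2 (2.2 equiv), THF–MeOH, −78 °C; aq. NH4Cl; then 1,8-diazabicyclo[5.4.0]undec-7-ene (0.2 equiv), CH2Cl2–MeOH, 0 °C to rt
Reagents that add atoms: none
Why: Electron-transfer reduction of the ene-1,4-dione (two electrons from divalent samarium, protons from methanol) gives the saturated diketone without the acid that lets the dienol of a diaryl ene-dione close back to the furan; C3 and C3'' then equilibrate through their enolates and settle trans to the C2 and C2'' aryl groups (both ring substituents equatorial), that is 3R and 3''R under control of the fixed centres, and in the protic medium the enolate should be reprotonated faster than it expels O1, whose bond lies near the nodal plane of the enolate.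

Step 10
Reactants: 15 (2S,3R,2''S,3''R)-4',4'''-dimethoxy-5,7,5'',7''-tetrakis(methoxymethoxy)-3,3''-biflavanone
Product: 16 (2S,3R,2''S,3''R)-5,7,5'',7''-tetrahydroxy-4',4'''-dimethoxy-3,3''-biflavanone
Conditions: HCl (1.25 M in MeOH), THF, 40 °C
Reagents that add atoms: none
Why: Acid-catalysed acetal exchange with methanol removes the four methoxymethyl groups (those on the chelated O5 first); aryl methyl ethers and flavanone rings tolerate dilute methanolic HCl, and any acid-promoted enolisation can only confirm the thermodynamic C3 configuration.

Step 11
Reactants: 16 (2S,3R,2''S,3''R)-5,7,5'',7''-tetrahydroxy-4',4'''-dimethoxy-3,3''-biflavanone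
Product: 17 ruixianglangdusu B, (2S,3R,2''S,3''R)-5,7,5''-trihydroxy-7'',4',4'''-trimethoxy-3,3''-biflavanone
Conditions: CH2N2 (about 1 equiv, in Et2O, added in portions), THF–MeOH, 0 °C
Reagents that add atoms: diazomethane, C=[N+]=[N-]
Why: O-Methylation of the most acidic phenol by diazomethane (proton transfer, then SN2 on methyldiazonium); the 7-hydroxyls are vinylogous acids while the 5-hydroxyls are held in hydrogen bonds to the C4 carbonyls, and since the two 7-hydroxyls are interchanged by the twofold axis one methylation gives 17 whichever reacts; the extent is statistical, so recovered 16 is resubmitted and the 7,7''-dimethyl ether is separated.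

## Compound list

1 | 5-iodobenzene-1,3-diol | Oc1cc(O)cc(I)c1 | starting material
2 | 1-iodo-3,5-bis(methoxymethoxy)benzene | COCOc1cc(I)cc(OCOC)c1 | intermediate
3 | 2-bromo-1-iodo-3,5-bis(methoxymethoxy)benzene | COCOc1cc(I)c(Br)c(OCOC)c1 | intermediate
4 | furan-3,4-dicarboxylic acid | O=C(O)c1cocc1C(=O)O | starting material
5 | furan-3,4-dicarbonyl dichloride | O=C(Cl)c1cocc1C(Cl)=O | intermediate (not isolated)
6 | N3,N4-dimethoxy-N3,N4-dimethylfuran-3,4-dicarboxamide | CON(C)C(=O)c1cocc1C(=O)N(C)OC | intermediate
7 | 4-methoxyphenylmagnesium bromide | COc1ccc([Mg]Br)cc1 | starting material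
8 | furan-3,4-diylbis[(4-methoxyphenyl)methanone] | COc1ccc(C(=O)c2cocc2C(=O)c2ccc(OC)cc2)cc1 | intermediate
9 | (R,R)-furan-3,4-diylbis[(4-methoxyphenyl)methanol] | COc1ccc([C@@H](O)c2cocc2[C@H](O)c2ccc(OC)cc2)cc1 | intermediate
10 | (R,R)-3,4-bis{[2-bromo-3,5-bis(methoxymethoxy)phenoxy](4-methoxyphenyl)methyl}furan | COc1ccc([C@@H](Oc2cc(OCOC)cc(OCOC)c2Br)c2cocc2[C@H](Oc2cc(OCOC)cc(OCOC)c2Br)c2ccc(OC)cc2)cc1 | intermediate (key-step precursor)
11 | (2R,2''R)-2,2''-bis(4-methoxyphenyl)-5,7,5'',7''-tetrakis(methoxymethoxy)-2H,2''H-furo[3,2-c:4,5-c']dichromene | COc1ccc([C@H]2Oc3cc(OCOC)cc(OCOC)c3-c3oc4c([C@@H](c5ccc(OC)cc5)Oc5cc(OCOC)cc(OCOC)c5-4)c32)cc1 | intermediate (key-step product)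
12 | endoperoxide of 11 (dioxygen bridge from C4 to C4'', C3=C3'' double bond, 2R,2''R) | COc1ccc([C@H]2Oc3cc(OCOC)cc(OCOC)c3[C@]5(OO6)O[C@]6(c3c(OCOC)cc(OCOC)cc3O[C@@H]7c3ccc(OC)cc3)C7=C25)cc1 | intermediate (not isolated)
13 | (Z)-(2R,2''R)-2,2''-bis(4-methoxyphenyl)-5,7,5'',7''-tetrakis(methoxymethoxy)-3,3''-bi(chroman-3-ylidene)-4,4''-dione | O=C1c2c(OCOC)cc(OCOC)cc2O[C@H](c2ccc(OC)cc2)/C1=C1/C(=O)c2c(OCOC)cc(OCOC)cc2O[C@@H]1c1ccc(OC)cc1 | intermediate
14 | (2S,2''S)-4',4'''-dimethoxy-5,7,5'',7''-tetrakis(methoxymethoxy)-3,3''-biflavanone, mixture of C3/C3'' epimers | COc1ccc([C@H]2Oc3cc(OCOC)cc(OCOC)c3C(=O)C2C2C(=O)c3c(OCOC)cc(OCOC)cc3O[C@@H]2c2ccc(OC)cc2)cc1 | intermediate (not isolated)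
15 | (2S,3R,2''S,3''R)-4',4'''-dimethoxy-5,7,5'',7''-tetrakis(methoxymethoxy)-3,3''-biflavanone | COc1ccc([C@H]2Oc3cc(OCOC)cc(OCOC)c3C(=O)[C@@H]2[C@H]2C(=O)c3c(OCOC)cc(OCOC)cc3O[C@@H]2c2ccc(OC)cc2)cc1 | intermediate
16 | (2S,3R,2''S,3''R)-5,7,5'',7''-tetrahydroxy-4',4'''-dimethoxy-3,3''-biflavanone | COc1ccc([C@H]2Oc3cc(O)cc(O)c3C(=O)[C@@H]2[C@H]2C(=O)c3c(O)cc(O)cc3O[C@@H]2c2ccc(OC)cc2)cc1 | intermediate
17 | ruixianglangdusu B | COc1ccc([C@H]2Oc3cc(O)cc(O)c3C(=O)[C@@H]2[C@H]2C(=O)c3c(O)cc(OC)cc3O[C@@H]2c2ccc(OC)cc2)cc1 | target

## Step count and risks

Total: 11 steps. Longest linear sequence: 9 steps (steps 3 to 11, from 4). The arene branch (steps 1 and 2) joins at step 6.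

**Step 7 (key step).** The likely failures are arylation at the ortho C–H of the 4-methoxyphenyl ring instead of the furan, reductive loss of bromine from the doubly ortho-substituted electron-rich bromide, or stalling after the first ring. Fallback: starting from 10, both furan α positions are deprotonated with TMPMgCl·LiCl, a base that leaves aryl bromides alone. This gives the 2,5-bis(chloromagnesio) derivative of 10 F1, which is transmetalated with ZnCl2 to the 2,5-bis(chlorozincio) derivative of 10 F2. Both rings are then closed by intramolecular Negishi coupling (Pd(OAc)2, 2-dicyclohexylphosphino-2',6'-dimethoxybiphenyl, THF, 60 °C), returning to the route at 11. The carbon that attacks is then fixed by the metalation and not by competition between C–H bonds.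

**Step 6.** Alkoxide and iodide are both hindered, so the second etherification may stay incomplete. The diaryl carbinol may also be oxidised to the ketone with reduction of the iodide, or lose configuration through reversible hydride transfer at copper. Fallback: starting from 9, the coupling is run with the unhindered, bromine-free iodide 2 under the same copper catalysis. This gives (R,R)-3,4-bis{[3,5-bis(methoxymethoxy)phenoxy](4-methoxyphenyl)methyl}furan F3. Its two rings are closed by twofold palladium-catalysed dehydrogenative C–H/C–H coupling (Pd(OAc)2, AgOAc, t-BuCO2H, 110 °C) between each furan α position and either of the two equivalent ortho positions of the aryl ether, returning at 11.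

**Step 9.** The samarium enolate may expel O1 (β-elimination) or the aryl ketones may be reduced further. During the base equilibration the rings may open by retro-oxa-Michael reaction, which would epimerise C2. Fallback: starting from 13, the C3=C3'' bond is hydrogenated over Pd/C (palladium on carbon; H2, EtOAc, rt), which leaves the acetals alone and gives 14. This is not treated with base but carried through the acidic acetal cleavage of step 10 to the C3/C3''-epimer mixture of the tetraol F4. That mixture is equilibrated through the enols in AcOH/NaOAc at 50 °C, where no enolate is formed, returning at 16.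

**Step 5.** The catalyst may distinguish the two aryl groups poorly or in the sense opposite to assumption 1, which gives much meso diol or the wrong enantiomer. Fallback: starting from 6, reduction with LiAlH4 (THF, −78 °C) gives furan-3,4-dicarbaldehyde F5. Its two aldehydes take up the aryl group enantioselectively from 4-methoxyphenylboronic acid and Et2Zn, with the enantiomer of 2-piperidino-1,1,2-triphenylethanol that delivers the (R)-carbinols as catalyst, returning at 9. The stereocentres are then set by C–C bond formation and not by hydride delivery.

Step 11 is reliable as a reaction; its limit is that conversion has to be held near one methylation, with recycling of 16.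

## Further compounds

F1 | step 7 | 2,5-bis(chloromagnesio) derivative of 10 | COc1ccc([C@@H](Oc2cc(OCOC)cc(OCOC)c2Br)c2c([Mg]Cl)oc([Mg]Cl)c2[C@H](Oc2cc(OCOC)cc(OCOC)c2Br)c2ccc(OC)cc2)cc1
F2 | step 7 | 2,5-bis(chlorozincio) derivative of 10 | COc1ccc([C@@H](Oc2cc(OCOC)cc(OCOC)c2Br)c2c([Zn]Cl)oc([Zn]Cl)c2[C@H](Oc2cc(OCOC)cc(OCOC)c2Br)c2ccc(OC)cc2)cc1
F3 | step 6 | (R,R)-3,4-bis{[3,5-bis(methoxymethoxy)phenoxy](4-methoxyphenyl)methyl}furan | COc1ccc([C@@H](Oc2cc(OCOC)cc(OCOC)c2)c2cocc2[C@H](Oc2cc(OCOC)cc(OCOC)c2)c2ccc(OC)cc2)cc1
F4 | step 9 | (2S,2''S)-5,7,5'',7''-tetrahydroxy-4',4'''-dimethoxy-3,3''-biflavanone, mixture of C3/C3'' epimers | COc1ccc([C@H]2Oc3cc(O)cc(O)c3C(=O)C2C2C(=O)c3c(O)cc(O)cc3O[C@@H]2c2ccc(OC)cc2)cc1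
F5 | step 5 | furan-3,4-dicarbaldehyde | O=Cc1cocc1C=O
A1 | alternative 1 | dimethyl 2,3-bis(4-methoxybenzoyl)succinate | COC(=O)C(C(=O)c1ccc(OC)cc1)C(C(=O)OC)C(=O)c1ccc(OC)cc1
A2 | alternative 1 | exo,exo-2,6-bis(4-methoxyphenyl)-3,7-dioxabicyclo[3.3.0]octane-4,8-dione | COc1ccc([C@@H]2OC(=O)[C@@H]3[C@H]2C(=O)O[C@H]3c2ccc(OC)cc2)cc1
A3 | alternative 2 | (2E,3E)-2,3-bis(4-methoxybenzylidene)succinic acid | COc1ccc(/C=C(/C(=O)O)C(=C/c2ccc(OC)cc2)\C(=O)O)cc1
A4 | alternative 2 | 3,5-bis(benzyloxy)benzyne | C1#CC(OCc2ccccc2)=CC(OCc2ccccc2)=C1
A5 | alternative 2 | bis(2'-hydroxy-4',6'-dibenzyloxychalcone) joined through the two α carbons | COc1ccc(/C=C(/C(=O)c2c(O)cc(OCc3ccccc3)cc2OCc2ccccc2)C(=C/c2ccc(OC)cc2)\C(=O)c2c(O)cc(OCc3ccccc3)cc2OCc2ccccc2)cc1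
A6 | alternative 3 | (E)-1-[2,4-bis(benzyloxy)-6-hydroxyphenyl]-3-(4-hydroxyphenyl)prop-2-en-1-one | O=C(/C=C/c1ccc(O)cc1)c1c(O)cc(OCc2ccccc2)cc1OCc1ccccc1
A7 | alternative 3 | 5,7,5'',7''-tetra-O-benzyl biflavanone with free 4'- and 4'''-hydroxyls | Oc1ccc([C@H]2Oc3cc(OCc4ccccc4)cc(OCc4ccccc4)c3C(=O)[C@@H]2[C@H]2C(=O)c3c(OCc4ccccc4)cc(OCc4ccccc4)cc3O[C@@H]2c2ccc(O)cc2)cc1
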